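4 questions stand on 6 flasks, and we reckon one of them, larch, by a ledger of its limiting reagent.

| setting | south-east | north-west | north | birch | alder | larch | ash | cedar | oak |
|---|---|---|---|---|---|---|---|---|---|
| starting material | 0.051 M | 0.65 M | 0.20 M | 0.20 M | 0.12 M | 0.30 M | 0.060 M | 0.20 M | 0.80 M |
| coupling partner | 0.19 M | 0.19 M | 0.19 M | 0.300 M | 0.190 M | 0.100 M | 0.190 M | 0.190 M | 0.300 M |
| free catalyst | 15 mM | 15 mM | 12 mM | 25 mM | 4.0 mM | 5.0 mM | 10 mM | 15 mM | 8.0 mM |
| remark | run made earlier | run made earlier | run made earlier |  |  |  |  |  |  |
| time |  |  |  | 4.0 min | 4.0 min | 4.0 min | 4.0 min | 4.0 min | 4.0 min |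

| run | time / s | product / % | starting material / % |
|---|---|---|---|
| south-east | 10.0 | 9.8 | 84.3 |
| south-east | 15.0 | 15.6 | 78.0 |
| south-east | 25.0 | 27.4 | 67.7 |
| south-east | 40.0 | 41.7 | 54.3 |
| south-east | 80.0 | 67.0 | 30.4 |
| south-east | 120 | 82.0 | 17.0 |
| north-west | 20.0 | 6.0 | 92.1 |
| north-west | 40.0 | 12.6 | 84.7 |
| north-west | 60.0 | 17.5 | 80.1 |
| north-west | 80.0 | 20.9 | 76.5 |
| north-west | 90.0 | 22.5 | 75.5 |
| north-west | 120 | 26.0 | 73.4 |
| north | 25.0 | 15.0 | 82.1 |
| north | 50.0 | 28.0 | 69.7 |
| north | 80.0 | 40.9 | 56.5 |
| north | 90.0 | 44.2 | 52.5 |
| north | 120 | 53.6 | 44.5 |

(standard deviation of a reading: 0.5 percentage points)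

- ranking by amount of product, in percent of the starting material charged, from high to low, at 4.0 min (birch / alder / larch / ash / cedar / oak)
- the same order at 15 min (birch / alder / larch / ash / cedar / oak)
- the amount of product, in percent of the starting material charged of the flask you put first, at 4.0 min
- the amount of product, in percent of the starting material charged of the flask you put last, at 4.0 min



Larch has a ceiling, partner charge over starting material charge, of 33.3%, the lowest of the set. Larch holds less partner than starting material, so the coupling partner is its limiting reagent, and on this ceiling we put larch last. The north-west run also has more starting material than partner, so we open the ledger there, at 80.0 s. Of the 0.19 M of partner charged, the first entry is product, 0.136 M. The starting material missing from the balance, 0.0169 M, is a reading of about the size of the catalyst charge, so we assume that it sits on the catalyst and book it as using no partner. On that booking the north-west books close with 0.0542 M of partner left.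

Now we replace the curve by its mean, a pseudo-first-order decay of the partner whose rate scales with the catalyst charge. This gives the clearance constant, the logarithm of charged over left partner, divided by catalyst charge times time: 1.05 M⁻¹ s⁻¹, a reading that carries the scatter of the run. Larch at 4.0 min has the same catalyst charge times time as north-west at this reading, and on this constant its time constant is 3.19 min; we carry the constant over although larch holds less starting material than north-west. Its ledger therefore reads: of 0.100 M charged, 0.0285 M left and 0.0715 M in product, which is 23.8% of the starting material, under the ceiling. To check the error of the mean, we take the north-west readings at 40.0 s and 120 s, which give 0.940 M⁻¹ s⁻¹ and 1.22 M⁻¹ s⁻¹, and these reckon larch at 22.5% and 25.7%. We commit to 23.8%.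

The forecast gave birch > ash > cedar > alder > oak > larch at 4.0 min and birch > ash > alder > cedar > oak > larch at 15 min, with 98.5% first and 25.5% last, holding that “One rate law fits all three runs”.

The simulation gives birch > ash > cedar > alder > oak > larch at 4.0 min and ash > birch > cedar > alder > oak > larch at 15 min, with 97.0% first and larch last at 23.4%.

    product + catalyst intermediate D → spent catalyst (k = 0.0610 M⁻¹ s⁻¹)
    coupling partner + catalyst intermediate A → catalyst intermediate B (k = 2.30 M⁻¹ s⁻¹)
    catalyst intermediate D → free catalyst + product (k = 0.630 s⁻¹)
    catalyst intermediate C ⇌ released group + catalyst intermediate D (K = 0.420 M, k = 56.0 s⁻¹)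
    starting material + free catalyst ⇌ catalyst intermediate A (K = 5.50 M⁻¹, k = 2.50 M⁻¹ s⁻¹)
    catalyst intermediate B → catalyst intermediate C (k = 3.90 s⁻¹)

In larch the clock runs longer than the partner's half-life by its step with catalyst intermediate A: that half-life is 2.3 min at 1.41 min, which, if held over the whole run, makes 1.77 half-lives, and the clearance constant gives 2.21 min, which makes 1.81. Larch holds 29% of its partner charge, unbound, at 4.00 min. For the neighbour of larch with 0.0085 M of free catalyst, the clearance constant gives 11.7% of the partner left and 29.4% product. The computed neighbour holds 12% of its partner charge, unbound, and 29.2% product.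

(Readings and results were generated by integration with made-up constants, and the scatter is random.)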